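Ring A, the 3-methoxyphenyl ring, is made rather than bought. Its oxygen-bearing carbon C1 and chain-bearing carbon C3 stand 1,3, which is what a Diels–Alder reaction of 2-(trimethylsilyloxy)butadiene (supplying C1, C2, C5, C6) with an (E)-nitroalkene (supplying C3, C4) delivers once the para-directing nitro group on C4 is removed. One cycloaddition forms the C2–C3 and C4–C5 bonds and closes ring A as a 4-nitrocyclohexanone. The dienophile is a 1-nitrobutene whose far end already carries the complete, bis-benzyl-protected diaryl ether bibenzyl (rings B, C, D). Radical denitration, palladium-catalysed dehydrogenation, O-methylation and hydrogenolysis then give the target.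

Key step: step 8

Assumption: the target is achiral; the two stereocentres formed in step 8 are racemic and vanish on aromatisation, so no absolute control is attempted.

Remark: in the cycloadduct the nitro group sits γ to the carbonyl carbon, where no E1cB loss of nitrous acid is available, so it is removed by radical reduction. Benzyl ethers protect both phenols because the regiodefined benzyl building blocks are commercial and the final hydrogenolysis cannot touch the methyl ether.

In names, Ar = 4-(benzyloxy)-3-{4-[2-(3-(benzyloxy)phenyl)ethyl]phenoxy}phenyl.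

Step 1
Reactants: 1 4-(benzyloxy)-3-hydroxybenzaldehyde; 2 methyl (triphenylphosphoranylidene)acetate
Product: 3 methyl (E)-3-[4-(benzyloxy)-3-hydroxyphenyl]prop-2-enoate
Conditions: toluene, 90 °C
Reagents that add atoms: none
Why: Wittig olefination with an ester-stabilised ylide is E-selective and tolerates the free phenol, and the regiochemistry of the two ring oxygens is already fixed in 1.

Step 2
Reactants: 3 methyl (E)-3-[4-(benzyloxy)-3-hydroxyphenyl]prop-2-enoate; 4 4-fluorobenzaldehyde
Product: 5 methyl (E)-3-[4-(benzyloxy)-3-(4-formylphenoxy)phenyl]prop-2-enoate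
Conditions: K2CO3, DMF, 120 °C
Reagents that add atoms: none
Why: Nucleophilic aromatic substitution (SNAr, addition–elimination) of the para-formyl-activated fluoride by the only phenoxide present forms the diaryl ether.

Step 3
Reactants: 6 3-(benzyloxy)benzyl bromide
Product: 7 [3-(benzyloxy)benzyl]triphenylphosphonium bromide
Conditions: PPh3, toluene, 110 °C
Reagents that add atoms: triphenylphosphine, c1ccc(cc1)P(c1ccccc1)c1ccccc1
Why: SN2 quaternisation of the phosphine by a benzylic bromide gives the salt, which precipitates from toluene.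

Step 4
Reactants: 5 methyl (E)-3-[4-(benzyloxy)-3-(4-formylphenoxy)phenyl]prop-2-enoate; 7 [3-(benzyloxy)benzyl]triphenylphosphonium bromide
Product: 8 methyl (E)-3-[4-(benzyloxy)-3-{4-[2-(3-(benzyloxy)phenyl)ethenyl]phenoxy}phenyl]prop-2-enoate (E/Z mixture at the stilbene alkene)
Conditions: K2CO3, 18-crown-6 (cat.), CH2Cl2, 40 °C
Reagents that add atoms: none
Why: Wittig olefination under mild solid–liquid phase-transfer conditions spares the methyl ester, and the E/Z mixture from the semi-stabilised ylide is irrelevant because the alkene is hydrogenated next.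

Step 5
Reactants: 8 methyl (E)-3-[4-(benzyloxy)-3-{4-[2-(3-(benzyloxy)phenyl)ethenyl]phenoxy}phenyl]prop-2-enoate
Product: 9 methyl 3-Ar-propanoate
Conditions: H2 (1 atm), 10% Pd/C, 2,2'-bipyridyl (0.5 equiv), EtOAc–MeOH, rt
Reagents that add atoms: none
Why: Heterogeneous catalytic hydrogenation saturates the cinnamate and stilbene alkenes, and the 2,2'-bipyridyl poison is the known means of suppressing hydrogenolysis of phenolic benzyl ethers on Pd/C.

Step 6
Reactants: 9 methyl 3-Ar-propanoate
Product: 10 3-Ar-propanal
Conditions: i-Bu2AlH (1.1 equiv), CH2Cl2, −78 °C; then MeOH, aq. potassium sodium tartrate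
Reagents that add atoms: none
Why: Partial ester reduction with i-Bu2AlH stops at the tetrahedral aluminium hemiacetal at −78 °C, so the aldehyde is released only after the hydride is quenched.

Step 7
Reactants: 10 3-Ar-propanal; 11 nitromethane
Product: 13 (E)-4-Ar-1-nitrobut-1-ene, via nitro alcohol 12 (not isolated)
Conditions: MeNO2 (10 equiv), KOt-Bu (10 mol %), THF–t-BuOH, 0 °C to rt; AcOH, evaporate; then MsCl, Et3N, CH2Cl2, −20 to 0 °C
Reagents that add atoms: none
Why: A Henry (nitroaldol) reaction followed by mesylation and E1cB elimination gives the thermodynamically preferred (E)-nitroalkene, and the racemic carbinol stereocentre of 12 is destroyed in the elimination.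

Step 8
Reactants: 13 (E)-4-Ar-1-nitrobut-1-ene; 14 2-(trimethylsilyloxy)buta-1,3-diene
Product: 16 racemic trans-3-(2-Ar-ethyl)-4-nitrocyclohexan-1-one, via silyl enol ether cycloadduct 15 (not isolated)
Conditions: 14 (4 equiv), BHT (cat.), toluene, 110 °C, sealed tube; evaporate; then 1 M HCl, THF, 0 °C to rt
Reagents that add atoms: none
Why: The diene, whose HOMO is raised by the 2-silyloxy group and is largest at C1, and the nitroalkene, whose LUMO is largest at the alkyl-bearing carbon, combine in a concerted, thermally allowed suprafacial [4+2] cycloaddition; the reaction type is the normal-electron-demand Diels–Alder reaction of nitroalkenes with 2-silyloxydienes. The six-membered carbocycle closes intermolecularly, both ring bonds (C2–C3 and C4–C5 of the future ring A) forming in the same step. The two new stereocentres, C3 and C4, are fixed relative to each other by the E geometry of the dienophile, which is transferred stereospecifically to the trans arrangement of chain and nitro group; the diene termini are unsubstituted, so no endo/exo question arises, and the adduct is racemic. The selectivity the step needs is regiochemical, chain 1,3 and nitro 1,4 to the oxygenated carbon, and it is secured by the nitro group as the only activating substituent on the alkene. Excess diene and a radical inhibitor counter diene polymerisation, and the dilute acid cleaves only the silyl enol ether of 15, leaving benzyl and diaryl ethers intact.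

Step 9
Reactants: 16 racemic trans-3-(2-Ar-ethyl)-4-nitrocyclohexan-1-one
Product: 17 racemic 3-(2-Ar-ethyl)cyclohexan-1-one
Conditions: Bu3SnH (5 equiv), AIBN (0.5 equiv, in portions), toluene, 110 °C; aq. KF work-up
Reagents that add atoms: none
Why: Radical chain denitration (Bu3Sn• adds to a nitro oxygen, the adduct fragments at the C–N bond, the secondary alkyl radical takes hydrogen from Bu3SnH) is a known way to remove secondary nitro groups at toluene reflux and leaves the ketone and benzyl ethers alone; the nitro-bearing stereocentre disappears.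

Step 10
Reactants: 17 racemic 3-(2-Ar-ethyl)cyclohexan-1-one
Product: 18 3-(2-Ar-ethyl)phenol
Conditions: Pd(OCOCF3)2 (5 mol %), 2-(dimethylamino)pyridine (10 mol %), TsOH·H2O (20 mol %), O2 (1 atm), DMSO, 80 °C
Reagents that add atoms: none
Why: Aerobic dehydrogenation of a cyclohexanone to a phenol with a divalent palladium catalyst (two rounds of α-palladation and β-hydride elimination, then tautomerisation) can give only the 3-substituted phenol from a 3-substituted ketone, and it erases the last stereocentre.

Step 11
Reactants: 18 3-(2-Ar-ethyl)phenol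
Product: 19 1-methoxy-3-(2-Ar-ethyl)benzene
Conditions: MeI, K2CO3, acetone, 50 °C
Reagents that add atoms: iodomethane, CI
Why: Williamson O-methylation of the only free phenol makes the ring A methyl ether distinct from the two benzyl-protected oxygens.

Step 12
Reactants: 19 1-methoxy-3-(2-Ar-ethyl)benzene
Product: 20 2-{4-[2-(3-hydroxyphenyl)ethyl]phenoxy}-4-[2-(3-methoxyphenyl)ethyl]phenol (target)
Conditions: H2 (1 atm), 10% Pd/C, EtOAc–MeOH, rt
Reagents that add atoms: none
Why: Catalytic hydrogenolysis cleaves both aryl benzyl ethers, while the aryl methyl ether, the diaryl ether and the saturated bridges are inert.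

Compound list
1 | 4-(benzyloxy)-3-hydroxybenzaldehyde | O=Cc1ccc(OCc2ccccc2)c(O)c1 | starting material
2 | methyl (triphenylphosphoranylidene)acetate | COC(=O)C=P(c1ccccc1)(c1ccccc1)c1ccccc1 | starting material
3 | methyl (E)-3-[4-(benzyloxy)-3-hydroxyphenyl]prop-2-enoate | COC(=O)/C=C/c1ccc(OCc2ccccc2)c(O)c1 | intermediate
4 | 4-fluorobenzaldehyde | O=Cc1ccc(F)cc1 | starting material
5 | methyl (E)-3-[4-(benzyloxy)-3-(4-formylphenoxy)phenyl]prop-2-enoate | COC(=O)/C=C/c1ccc(OCc2ccccc2)c(Oc2ccc(C=O)cc2)c1 | intermediate
6 | 3-(benzyloxy)benzyl bromide | BrCc1cccc(OCc2ccccc2)c1 | starting material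
7 | [3-(benzyloxy)benzyl]triphenylphosphonium bromide | [Br-].c1ccc(cc1)[P+](Cc1cccc(OCc2ccccc2)c1)(c1ccccc1)c1ccccc1 | intermediate
8 | methyl (E)-3-[4-(benzyloxy)-3-{4-[2-(3-(benzyloxy)phenyl)ethenyl]phenoxy}phenyl]prop-2-enoate, E/Z mixture at the stilbene alkene (written without configuration there) | COC(=O)/C=C/c1ccc(OCc2ccccc2)c(Oc2ccc(C=Cc3cccc(OCc4ccccc4)c3)cc2)c1 | intermediate
9 | methyl 3-Ar-propanoate | COC(=O)CCc1ccc(OCc2ccccc2)c(Oc2ccc(CCc3cccc(OCc4ccccc4)c3)cc2)c1 | intermediate
10 | 3-Ar-propanal | O=CCCc1ccc(OCc2ccccc2)c(Oc2ccc(CCc3cccc(OCc4ccccc4)c3)cc2)c1 | intermediate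
11 | nitromethane | C[N+](=O)[O-] | starting material
12 | racemic 4-Ar-1-nitrobutan-2-ol | [O-][N+](=O)CC(O)CCc1ccc(OCc2ccccc2)c(Oc2ccc(CCc3cccc(OCc4ccccc4)c3)cc2)c1 | intermediate (not isolated)
13 | (E)-4-Ar-1-nitrobut-1-ene | [O-][N+](=O)/C=C/CCc1ccc(OCc2ccccc2)c(Oc2ccc(CCc3cccc(OCc4ccccc4)c3)cc2)c1 | intermediate
14 | 2-(trimethylsilyloxy)buta-1,3-diene | C=CC(=C)O[Si](C)(C)C | starting material
15 | racemic trans-4-nitro-5-(2-Ar-ethyl)-1-(trimethylsilyloxy)cyclohex-1-ene (one enantiomer drawn) | C[Si](C)(C)OC1=CC[C@@H]([N+](=O)[O-])[C@H](CCc2ccc(OCc3ccccc3)c(Oc3ccc(CCc4cccc(OCc5ccccc5)c4)cc3)c2)C1 | intermediate (not isolated)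
16 | racemic trans-3-(2-Ar-ethyl)-4-nitrocyclohexan-1-one (one enantiomer drawn) | O=C1CC[C@@H]([N+](=O)[O-])[C@H](CCc2ccc(OCc3ccccc3)c(Oc3ccc(CCc4cccc(OCc5ccccc5)c4)cc3)c2)C1 | intermediate
17 | racemic 3-(2-Ar-ethyl)cyclohexan-1-one (stereocentre written without configuration) | O=C1CCCC(CCc2ccc(OCc3ccccc3)c(Oc3ccc(CCc4cccc(OCc5ccccc5)c4)cc3)c2)C1 | intermediate
18 | 3-(2-Ar-ethyl)phenol | Oc1cccc(CCc2ccc(OCc3ccccc3)c(Oc3ccc(CCc4cccc(OCc5ccccc5)c4)cc3)c2)c1 | intermediate
19 | 1-methoxy-3-(2-Ar-ethyl)benzene | COc1cccc(CCc2ccc(OCc3ccccc3)c(Oc3ccc(CCc4cccc(OCc5ccccc5)c4)cc3)c2)c1 | intermediate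
20 | 2-{4-[2-(3-hydroxyphenyl)ethyl]phenoxy}-4-[2-(3-methoxyphenyl)ethyl]phenol (achiral) | COc1cccc(CCc2ccc(O)c(Oc3ccc(CCc4cccc(O)c4)cc3)c2)c1 | target

Total step count: 12. Longest linear sequence: 11 steps (steps 1, 2 and 4 to 12, from compound 1); step 3 is a one-step side branch.

Steps most likely to fail

Step 8 (cycloaddition). The cycloaddition of the unactivated aliphatic nitroalkene may be slower than thermal polymerisation or adventitious hydrolysis of the diene, and on long heating the nitroalkene may drift to its allylic isomer. The fallback brings ring A in as a ready-made arene, with no cycloaddition. Setting out from 1, a Wittig reaction with commercial (3-methoxybenzyl)triphenylphosphonium chloride (KOt-Bu, THF) would give the stilbene phenol 2-(benzyloxy)-5-[2-(3-methoxyphenyl)ethenyl]phenol F1. SNAr with 4 (K2CO3, DMF, 120 °C) would give the aldehyde 4-{2-(benzyloxy)-5-[2-(3-methoxyphenyl)ethenyl]phenoxy}benzaldehyde F2. A Wittig reaction with 7 under the conditions of step 4 would give the bis-stilbene 1-(benzyloxy)-2-{4-[2-(3-(benzyloxy)phenyl)ethenyl]phenoxy}-4-[2-(3-methoxyphenyl)ethenyl]benzene F3. Hydrogenation over the poisoned catalyst of step 5 would saturate both alkenes and rejoin the route at 19.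

Step 9 (denitration). Fragmentation of the tin-bound nitroxyl radical at the secondary C–N bond may be slow, so that reduction at nitrogen towards the oxime, or stalling at partial conversion, takes over. The fallback builds ring A by a nitro-free annulation. Setting out from 10, a Wittig reaction with (triphenylphosphoranylidene)acetaldehyde (toluene, 80 °C) would give the enal (E)-5-Ar-pent-2-enal F4. Michael addition of tert-butyl acetoacetate under secondary-amine catalysis (diphenylprolinol trimethylsilyl ether, either enantiomer), followed by intramolecular aldol condensation, would give tert-butyl 6-(2-Ar-ethyl)-2-oxocyclohex-3-ene-1-carboxylate F5. TsOH in toluene at 80 °C would cleave the tert-butyl ester and decarboxylate to 5-(2-Ar-ethyl)cyclohex-2-en-1-one F6. The aerobic palladium dehydrogenation of step 10, here needing only one dehydrogenation, would then give phenol 18.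

Step 7 (nitroalkene formation). During the base-mediated elimination the conjugated nitroalkene may isomerise to the allylic nitro compound or add a second nitronate and oligomerise. The fallback nitrates an alkene instead of dehydrating a nitro alcohol. Setting out from 10, methylenation with Ph3P=CH2 (from methyltriphenylphosphonium bromide and KOt-Bu, THF, 0 °C) would give the terminal alkene 4-Ar-but-1-ene F7. Radical nitration with AgNO2 and TEMPO (1,2-dichloroethane, 70 °C) would then give the (E)-nitroalkene 13 under non-basic conditions.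

Further compounds
F1 | step 8 | 2-(benzyloxy)-5-[2-(3-methoxyphenyl)ethenyl]phenol (E/Z mixture) | COc1cccc(C=Cc2ccc(OCc3ccccc3)c(O)c2)c1
F2 | step 8 | 4-{2-(benzyloxy)-5-[2-(3-methoxyphenyl)ethenyl]phenoxy}benzaldehyde (E/Z mixture) | COc1cccc(C=Cc2ccc(OCc3ccccc3)c(Oc3ccc(C=O)cc3)c2)c1
F3 | step 8 | 1-(benzyloxy)-2-{4-[2-(3-(benzyloxy)phenyl)ethenyl]phenoxy}-4-[2-(3-methoxyphenyl)ethenyl]benzene (E/Z mixtures) | COc1cccc(C=Cc2ccc(OCc3ccccc3)c(Oc3ccc(C=Cc4cccc(OCc5ccccc5)c4)cc3)c2)c1
F4 | step 9 | (E)-5-Ar-pent-2-enal | O=C/C=C/CCc1ccc(OCc2ccccc2)c(Oc2ccc(CCc3cccc(OCc4ccccc4)c3)cc2)c1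
F5 | step 9 | tert-butyl 6-(2-Ar-ethyl)-2-oxocyclohex-3-ene-1-carboxylate (diastereomer mixture, written without configuration) | CC(C)(C)OC(=O)C1C(=O)C=CCC1CCc2ccc(OCc3ccccc3)c(Oc3ccc(CCc4cccc(OCc5ccccc5)c4)cc3)c2
F6 | step 9 | 5-(2-Ar-ethyl)cyclohex-2-en-1-one (stereocentre written without configuration) | O=C1C=CCC(CCc2ccc(OCc3ccccc3)c(Oc3ccc(CCc4cccc(OCc5ccccc5)c4)cc3)c2)C1
F7 | step 7 | 4-Ar-but-1-ene | C=CCCc1ccc(OCc2ccccc2)c(Oc2ccc(CCc3cccc(OCc4ccccc4)c3)cc2)c1
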